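**Plan**

- Numbering (1,10-seco-eudesmanolide): carbocycle C5–C10; lactone C7–C11(=C13)–C12(=O)–O–C8; C14 on C10; side chain C4(C15)–C3–C2–C1 on C5; angelate on O6.
- Retrosynthesis: cut the O6–acyl bond and C11=C13; trade the C5=C10 π bond for a C5 sulfone (loss of PhSO2H); reopen the lactone to a C8–O–C14 acetal bridge; cut C4–C5; then cut C5–C10 and C7–C8 together.
- Enabling feature: O6 and O8 are 1,3 across C7 (aldol pattern), C14 as CHO is 1,5 to C6 (Michael pattern), and O8/C14 are 1,4-related. A ketone C5–C6–C7 and an enal C8–C9–C10–C14 therefore close the six-membered ring in one (3+3) annulation, locked as a 6-oxabicyclo[3.2.1]octanone.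
- Forward order: carbocycle first (sulfone plus enal), then the C4 side chain by a second Michael addition, C6 reduction, lactone ring by acetal hydrolysis, C5=C10 by sulfinate loss, C14 reduction, α-methylenation, angelate.
- Stereochemistry: C10 from the (R)-diarylprolinol silyl ether, relayed to C8 (the bridge spans one face) and C7 (equatorial); C4 from the (S)-catalyst; C6 from hydride delivery anti to the axial side chain; C5 and C10 are flattened later.

Key step: step 2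

Remark: the sulfonyl carbon C5 (until step 3) and the acetal carbon C14 are carried as epimer mixtures; their SMILES are left open at those atoms.

**Step 1**
Reactants: 1 methyl 5-bromo-4-oxopentanoate; 2 sodium benzenesulfinate
Product: 3 methyl 4-oxo-5-(phenylsulfonyl)pentanoate
Conditions: DMF, rt
Reagents that add atoms: none
Why: SN2 S-alkylation of the sulfinate by the α-bromo ketone should give the β-keto sulfone.

**Step 2**
Reactants: 3 methyl 4-oxo-5-(phenylsulfonyl)pentanoate (slight excess); 4 (E)-4,4-dimethoxybut-2-enal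
Product: 6 methyl 2-[(1R,4R,5R)-7-methoxy-3-oxo-2-(phenylsulfonyl)-6-oxabicyclo[3.2.1]octan-4-yl]acetate, via Michael adduct 5 (not isolated)
Conditions: (R)-2-[diphenyl(trimethylsilyloxy)methyl]pyrrolidine (10 mol%), PhCO2H (10 mol%), toluene, 0 °C to rt; then CH2Cl2, camphorsulfonic acid (30 mol%), rt, same flask
Reagents that add atoms: none
Why: The catalyst turns 4 into an iminium ion and the sulfone-activated C5 of 3 adds to C10 (Michael addition, C5–C10); camphorsulfonic acid then ionises the acetal, the C8 aldehyde oxygen closes on C14 to a 2-methoxyoxolan-5-ylium ion, and the C6/C7 enol attacks C8 (C7–C8). Closest known types are diarylprolinol silyl ether-catalysed Michael additions of β-keto sulfones to enals, Michael/aldol (3+3) annulations of 1,3-dicarbonyl donors with enals, and enol additions to cyclic oxocarbenium ions of 2,5-dialkoxyoxolanes. The carbocycle closes in the 6-(enolendo)-exo-trig mode (the 5-(enolendo) alternative at C14 is disfavoured) and the oxolane by 5-exo attack of the carbonyl oxygen on the C14 oxocarbenium. C10 is set by the catalyst, whose CPh2OSiMe3 group shields one face of the iminium ion; C8 follows from C10 because the C8–O–C14 bridge can only span one face of the new ring; C7 should settle with its acetate arm equatorial (cis to the bridge oxygen) by acid-mediated epimerisation next to the ketone; C5 and C14 stay mixed. The step needs C- over O-cyclisation and single addition at C5: O-linked acetals reopen under the acid while the C7–C8 bond does not, and 3 is used in slight excess.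

**Step 3**
Reactants: 6 methyl 2-[(1R,4R,5R)-7-methoxy-3-oxo-2-(phenylsulfonyl)-6-oxabicyclo[3.2.1]octan-4-yl]acetate; 7 (E)-but-2-enal
Product: 8 methyl 2-[(1R,2S,4R,5R)-7-methoxy-3-oxo-2-[(2R)-4-oxobutan-2-yl]-2-(phenylsulfonyl)-6-oxabicyclo[3.2.1]octan-4-yl]acetate
Conditions: (S)-2-[diphenyl(trimethylsilyloxy)methyl]pyrrolidine (20 mol%), PhCO2H (20 mol%), toluene, rt
Reagents that add atoms: none
Why: Iminium-ion Michael addition of the cyclic β-keto sulfone; the C5 enol should be attacked on the face opposite the acetal bridge, and C4 is set by the catalyst shielding one face of the crotonaldehyde iminium ion.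

**Step 4**
Reactants: 8 methyl 2-[(1R,2S,4R,5R)-7-methoxy-3-oxo-2-[(2R)-4-oxobutan-2-yl]-2-(phenylsulfonyl)-6-oxabicyclo[3.2.1]octan-4-yl]acetate
Product: 9 methyl 2-[(1R,2S,4R,5R)-7-methoxy-3-oxo-2-[(2R)-pent-4-en-2-yl]-2-(phenylsulfonyl)-6-oxabicyclo[3.2.1]octan-4-yl]acetate
Conditions: Ph3PCH3Br, KN(SiMe3)2 (slight deficit to the salt), THF, −78 to 0 °C
Reagents that add atoms: methyltriphenylphosphonium bromide C[P+](c1ccccc1)(c1ccccc1)c1ccccc1.[Br-]
Why: Wittig methylenation; the aldehyde should react far faster than the ketone flanked by a quaternary carbon or the ester.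

**Step 5**
Reactants: 9 methyl 2-[(1R,2S,4R,5R)-7-methoxy-3-oxo-2-[(2R)-pent-4-en-2-yl]-2-(phenylsulfonyl)-6-oxabicyclo[3.2.1]octan-4-yl]acetate
Product: 10 methyl 2-[(1R,2S,3S,4S,5R)-3-hydroxy-7-methoxy-2-[(2R)-pent-4-en-2-yl]-2-(phenylsulfonyl)-6-oxabicyclo[3.2.1]octan-4-yl]acetate
Conditions: NaBH4, CeCl3·7H2O, MeOH, −40 to 0 °C
Reagents that add atoms: none
Why: Luche reduction; the face away from the bridge is blocked by the axial C4 side chain on quaternary C5, so hydride should enter from the bridge side and leave the C6 hydroxyl equatorial, trans to the C7 arm.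

**Step 6**
Reactants: 10 methyl 2-[(1R,2S,3S,4S,5R)-3-hydroxy-7-methoxy-2-[(2R)-pent-4-en-2-yl]-2-(phenylsulfonyl)-6-oxabicyclo[3.2.1]octan-4-yl]acetate
Product: 11 methyl 2-[(1R,2S,3S,4R,5R)-3-[(tert-butyldimethylsilyl)oxy]-7-methoxy-2-[(2R)-pent-4-en-2-yl]-2-(phenylsulfonyl)-6-oxabicyclo[3.2.1]octan-4-yl]acetate
Conditions: TBSOTf, 2,6-lutidine, CH2Cl2, 0 °C to rt
Reagents that add atoms: tert-butyldimethylsilyl trifluoromethanesulfonate CC(C)(C)[Si](C)(C)OS(=O)(=O)C(F)(F)F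
Why: Silyl triflate silylation of a hindered secondary alcohol; it keeps O6 away from the C12 ester when the lactone is closed.

**Step 7**
Reactants: 11 methyl 2-[(1R,2S,3S,4R,5R)-3-[(tert-butyldimethylsilyl)oxy]-7-methoxy-2-[(2R)-pent-4-en-2-yl]-2-(phenylsulfonyl)-6-oxabicyclo[3.2.1]octan-4-yl]acetate
Product: 13 methyl 2-[(1R,2S,3S,4R,5R)-3-[(tert-butyldimethylsilyl)oxy]-2-[(2R)-5-hydroxypentan-2-yl]-7-methoxy-2-(phenylsulfonyl)-6-oxabicyclo[3.2.1]octan-4-yl]acetate, via B-alkyl-9-BBN adduct 12 (not isolated)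
Conditions: 9-borabicyclo[3.3.1]nonane (9-BBN), THF, rt; then 30% H2O2, NaOAc, H2O, 0 °C
Reagents that add atoms: hydrogen peroxide OO
Why: Brown hydroboration–oxidation of the terminal alkene, anti-Markovnikov, with buffered oxidation to spare the methyl ester.

**Step 8**
Reactants: 13 methyl 2-[(1R,2S,3S,4R,5R)-3-[(tert-butyldimethylsilyl)oxy]-2-[(2R)-5-hydroxypentan-2-yl]-7-methoxy-2-(phenylsulfonyl)-6-oxabicyclo[3.2.1]octan-4-yl]acetate
Product: 15 (3aR,4S,5S,6R,7aR)-4-[(tert-butyldimethylsilyl)oxy]-5-[(2R)-5-hydroxypentan-2-yl]-2-oxo-5-(phenylsulfonyl)octahydro-1-benzofuran-6-carbaldehyde, via lactol 14 (not isolated)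
Conditions: AcOH/THF/H2O (3:1:1), 50 °C; then PPTS (cat.), toluene, 60 °C
Reagents that add atoms: water O
Why: Acetal hydrolysis gives the lactol, whose open hydroxy aldehyde form lactonises through the C8 hydroxyl onto the cis C7 acetate arm (cis-fused γ-lactone); the hindered secondary silyl ether should survive.

**Step 9**
Reactants: 15 (3aR,4S,5S,6R,7aR)-4-[(tert-butyldimethylsilyl)oxy]-5-[(2R)-5-hydroxypentan-2-yl]-2-oxo-5-(phenylsulfonyl)octahydro-1-benzofuran-6-carbaldehyde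
Product: 17 (3aR,4S,7aR)-4-[(tert-butyldimethylsilyl)oxy]-6-(hydroxymethyl)-5-[(2R)-5-hydroxypentan-2-yl]-3a,4,7,7a-tetrahydro-1-benzofuran-2(3H)-one, via enal 16 (not isolated)
Conditions: Et3N, CH2Cl2, 0 °C; then MeOH, CeCl3·7H2O, NaBH4, −78 °C
Reagents that add atoms: none
Why: E1cB loss of benzenesulfinate from C5 through the C10 aldehyde enolate places the tetrasubstituted C5=C10 alkene regiospecifically, and Luche reduction takes the enal to the C14 alcohol without touching the lactone.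

**Step 10**
Reactants: 17 (3aR,4S,7aR)-4-[(tert-butyldimethylsilyl)oxy]-6-(hydroxymethyl)-5-[(2R)-5-hydroxypentan-2-yl]-3a,4,7,7a-tetrahydro-1-benzofuran-2(3H)-one
Product: 18 (3aR,4S,7aR)-4-[(tert-butyldimethylsilyl)oxy]-6-{[(tert-butyldiphenylsilyl)oxy]methyl}-5-{(2R)-5-[(tert-butyldiphenylsilyl)oxy]pentan-2-yl}-3a,4,7,7a-tetrahydro-1-benzofuran-2(3H)-one
Conditions: TBDPSCl (2.5 equiv), imidazole, DMF, rt
Reagents that add atoms: tert-butyl(chloro)diphenylsilane CC(C)(C)[Si](Cl)(c1ccccc1)c1ccccc1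
Why: Silylation of both primary alcohols with a group that outlasts the later removal of the C6 silyl ether.

**Step 11**
Reactants: 18 (3aR,4S,7aR)-4-[(tert-butyldimethylsilyl)oxy]-6-{[(tert-butyldiphenylsilyl)oxy]methyl}-5-{(2R)-5-[(tert-butyldiphenylsilyl)oxy]pentan-2-yl}-3a,4,7,7a-tetrahydro-1-benzofuran-2(3H)-one
Product: 21 (3aR,4S,7aR)-4-[(tert-butyldimethylsilyl)oxy]-6-{[(tert-butyldiphenylsilyl)oxy]methyl}-5-{(2R)-5-[(tert-butyldiphenylsilyl)oxy]pentan-2-yl}-3-methylidene-3a,4,7,7a-tetrahydro-1-benzofuran-2(3H)-one, via Mannich base 19 (not isolated), via ammonium iodide 20 (not isolated)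
Conditions: LiN(SiMe3)2, THF, −78 °C; Me2N=CH2 I (Eschenmoser's salt), −78 °C to rt; then MeI, MeOH, rt; then NaHCO3 (aq), CH2Cl2
Reagents that add atoms: N,N-dimethylmethyleneiminium iodide C=[N+](C)C.[I-]
Why: Eschenmoser methylenation (lactone enolate Mannich reaction, N-methylation, Hofmann-type elimination); the lactone α-CH2 is the only acidic site left.

**Step 12**
Reactants: 21 (3aR,4S,7aR)-4-[(tert-butyldimethylsilyl)oxy]-6-{[(tert-butyldiphenylsilyl)oxy]methyl}-5-{(2R)-5-[(tert-butyldiphenylsilyl)oxy]pentan-2-yl}-3-methylidene-3a,4,7,7a-tetrahydro-1-benzofuran-2(3H)-one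
Product: 22 (3aS,4S,7aR)-6-{[(tert-butyldiphenylsilyl)oxy]methyl}-5-{(2R)-5-[(tert-butyldiphenylsilyl)oxy]pentan-2-yl}-4-hydroxy-3-methylidene-3a,4,7,7a-tetrahydro-1-benzofuran-2(3H)-one
Conditions: HF·pyridine, pyridine, THF, 0 °C, stopped when 21 is consumed
Reagents that add atoms: none
Why: Fluoride desilylation; the tert-butyldimethylsilyl ether should cleave well before the two primary tert-butyldiphenylsilyl ethers.

**Step 13**
Reactants: 22 (3aS,4S,7aR)-6-{[(tert-butyldiphenylsilyl)oxy]methyl}-5-{(2R)-5-[(tert-butyldiphenylsilyl)oxy]pentan-2-yl}-4-hydroxy-3-methylidene-3a,4,7,7a-tetrahydro-1-benzofuran-2(3H)-one; 23 angelic acid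
Product: 25 (3aR,4S,7aR)-6-{[(tert-butyldiphenylsilyl)oxy]methyl}-5-{(2R)-5-[(tert-butyldiphenylsilyl)oxy]pentan-2-yl}-3-methylidene-2-oxo-2,3,3a,4,7,7a-hexahydro-1-benzofuran-4-yl (2Z)-2-methylbut-2-enoate, via mixed anhydride 24 (not isolated)
Conditions: 2,4,6-trichlorobenzoyl chloride, Et3N, toluene, rt; then 22, 80 °C, no DMAP
Reagents that add atoms: none
Why: Yamaguchi-type esterification through the trichlorobenzoyl mixed anhydride; leaving out the nucleophilic catalyst should keep the Z (angelate) geometry.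

**Step 14**
Reactants: 25 (3aR,4S,7aR)-6-{[(tert-butyldiphenylsilyl)oxy]methyl}-5-{(2R)-5-[(tert-butyldiphenylsilyl)oxy]pentan-2-yl}-3-methylidene-2-oxo-2,3,3a,4,7,7a-hexahydro-1-benzofuran-4-yl (2Z)-2-methylbut-2-enoate
Product: 26 (3aR,4S,7aR)-6-(hydroxymethyl)-5-[(2R)-5-hydroxypentan-2-yl]-3-methylidene-2-oxo-2,3,3a,4,7,7a-hexahydro-1-benzofuran-4-yl (2Z)-2-methylbut-2-enoate
Conditions: HF·pyridine (excess), THF, rt
Reagents that add atoms: none
Why: Acidic fluoride desilylation of both primary ethers; the angelate and the α-methylene lactone should tolerate it.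

**Compound list**

1 | methyl 5-bromo-4-oxopentanoate | COC(=O)CCC(=O)CBr | starting material
2 | sodium benzenesulfinate | [Na+].[O-]S(=O)c1ccccc1 | starting material
3 | methyl 4-oxo-5-(phenylsulfonyl)pentanoate | COC(=O)CCC(=O)CS(=O)(=O)c1ccccc1 | intermediate
4 | (E)-4,4-dimethoxybut-2-enal | COC(OC)/C=C/C=O | starting material
5 | methyl (6R)-6-(dimethoxymethyl)-4,8-dioxo-5-(phenylsulfonyl)octanoate (Michael adduct, epimers at the sulfonyl carbon) | COC(=O)CCC(=O)C(S(=O)(=O)c1ccccc1)[C@H](CC=O)C(OC)OC | intermediate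
6 | methyl 2-[(1R,4R,5R)-7-methoxy-3-oxo-2-(phenylsulfonyl)-6-oxabicyclo[3.2.1]octan-4-yl]acetate (acetate arm equatorial, cis to the ring oxygen; epimers at the sulfonyl and acetal carbons) | COC(=O)C[C@H]1C(=O)C(S(=O)(=O)c3ccccc3)[C@@H]2C[C@H]1OC2OC | intermediate
7 | (E)-but-2-enal | C/C=C/C=O | starting material
8 | methyl 2-[(1R,2S,4R,5R)-7-methoxy-3-oxo-2-[(2R)-4-oxobutan-2-yl]-2-(phenylsulfonyl)-6-oxabicyclo[3.2.1]octan-4-yl]acetate (side chain on the face opposite the bridge; acetal epimers) | COC(=O)C[C@H]1C(=O)[C@](S(=O)(=O)c3ccccc3)([C@H](C)CC=O)[C@@H]2C[C@H]1OC2OC | intermediate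
9 | methyl 2-[(1R,2S,4R,5R)-7-methoxy-3-oxo-2-[(2R)-pent-4-en-2-yl]-2-(phenylsulfonyl)-6-oxabicyclo[3.2.1]octan-4-yl]acetate | COC(=O)C[C@H]1C(=O)[C@](S(=O)(=O)c3ccccc3)([C@H](C)CC=C)[C@@H]2C[C@H]1OC2OC | intermediate
10 | methyl 2-[(1R,2S,3S,4S,5R)-3-hydroxy-7-methoxy-2-[(2R)-pent-4-en-2-yl]-2-(phenylsulfonyl)-6-oxabicyclo[3.2.1]octan-4-yl]acetate (hydroxyl equatorial, trans to the acetate arm) | COC(=O)C[C@H]1[C@H](O)[C@](S(=O)(=O)c3ccccc3)([C@H](C)CC=C)[C@@H]2C[C@H]1OC2OC | intermediate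
11 | methyl 2-[(1R,2S,3S,4R,5R)-3-[(tert-butyldimethylsilyl)oxy]-7-methoxy-2-[(2R)-pent-4-en-2-yl]-2-(phenylsulfonyl)-6-oxabicyclo[3.2.1]octan-4-yl]acetate | COC(=O)C[C@H]1[C@H](O[Si](C)(C)C(C)(C)C)[C@](S(=O)(=O)c3ccccc3)([C@H](C)CC=C)[C@@H]2C[C@H]1OC2OC | intermediate
12 | B-alkyl-9-BBN adduct of 11 (boron on the terminal carbon of the side chain) | COC(=O)C[C@H]1[C@H](O[Si](C)(C)C(C)(C)C)[C@](S(=O)(=O)c3ccccc3)([C@H](C)CCCB4C5CCCC4CCC5)[C@@H]2C[C@H]1OC2OC | intermediate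
13 | methyl 2-[(1R,2S,3S,4R,5R)-3-[(tert-butyldimethylsilyl)oxy]-2-[(2R)-5-hydroxypentan-2-yl]-7-methoxy-2-(phenylsulfonyl)-6-oxabicyclo[3.2.1]octan-4-yl]acetate | COC(=O)C[C@H]1[C@H](O[Si](C)(C)C(C)(C)C)[C@](S(=O)(=O)c3ccccc3)([C@H](C)CCCO)[C@@H]2C[C@H]1OC2OC | intermediate
14 | methyl 2-[(1R,2S,3S,4R,5R)-3-[(tert-butyldimethylsilyl)oxy]-7-hydroxy-2-[(2R)-5-hydroxypentan-2-yl]-2-(phenylsulfonyl)-6-oxabicyclo[3.2.1]octan-4-yl]acetate (lactol) | COC(=O)C[C@H]1[C@H](O[Si](C)(C)C(C)(C)C)[C@](S(=O)(=O)c3ccccc3)([C@H](C)CCCO)[C@@H]2C[C@H]1OC2O | intermediate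
15 | (3aR,4S,5S,6R,7aR)-4-[(tert-butyldimethylsilyl)oxy]-5-[(2R)-5-hydroxypentan-2-yl]-2-oxo-5-(phenylsulfonyl)octahydro-1-benzofuran-6-carbaldehyde (cis-fused lactone) | C1C(=O)O[C@@H]2C[C@H](C=O)[C@@](S(=O)(=O)c3ccccc3)([C@H](C)CCCO)[C@@H](O[Si](C)(C)C(C)(C)C)[C@H]12 | intermediate
16 | (3aR,4S,7aR)-4-[(tert-butyldimethylsilyl)oxy]-5-[(2R)-5-hydroxypentan-2-yl]-2-oxo-2,3,3a,4,7,7a-hexahydro-1-benzofuran-6-carbaldehyde (enal) | C1C(=O)O[C@@H]2CC(C=O)=C([C@H](C)CCCO)[C@@H](O[Si](C)(C)C(C)(C)C)[C@H]12 | intermediate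
17 | (3aR,4S,7aR)-4-[(tert-butyldimethylsilyl)oxy]-6-(hydroxymethyl)-5-[(2R)-5-hydroxypentan-2-yl]-3a,4,7,7a-tetrahydro-1-benzofuran-2(3H)-one | C1C(=O)O[C@@H]2CC(CO)=C([C@H](C)CCCO)[C@@H](O[Si](C)(C)C(C)(C)C)[C@H]12 | intermediate
18 | (3aR,4S,7aR)-4-[(tert-butyldimethylsilyl)oxy]-6-{[(tert-butyldiphenylsilyl)oxy]methyl}-5-{(2R)-5-[(tert-butyldiphenylsilyl)oxy]pentan-2-yl}-3a,4,7,7a-tetrahydro-1-benzofuran-2(3H)-one | C1C(=O)O[C@@H]2CC(CO[Si](c3ccccc3)(c3ccccc3)C(C)(C)C)=C([C@H](C)CCCO[Si](c3ccccc3)(c3ccccc3)C(C)(C)C)[C@@H](O[Si](C)(C)C(C)(C)C)[C@H]12 | intermediate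
19 | 3-[(dimethylamino)methyl] derivative of 18 (Mannich base, epimers at the lactone α-carbon) | CN(C)CC1C(=O)O[C@@H]2CC(CO[Si](c3ccccc3)(c3ccccc3)C(C)(C)C)=C([C@H](C)CCCO[Si](c3ccccc3)(c3ccccc3)C(C)(C)C)[C@@H](O[Si](C)(C)C(C)(C)C)[C@H]12 | intermediate
20 | trimethylammonium iodide of 19 | C[N+](C)(C)CC1C(=O)O[C@@H]2CC(CO[Si](c3ccccc3)(c3ccccc3)C(C)(C)C)=C([C@H](C)CCCO[Si](c3ccccc3)(c3ccccc3)C(C)(C)C)[C@@H](O[Si](C)(C)C(C)(C)C)[C@H]12.[I-] | intermediate
21 | (3aR,4S,7aR)-4-[(tert-butyldimethylsilyl)oxy]-6-{[(tert-butyldiphenylsilyl)oxy]methyl}-5-{(2R)-5-[(tert-butyldiphenylsilyl)oxy]pentan-2-yl}-3-methylidene-3a,4,7,7a-tetrahydro-1-benzofuran-2(3H)-one | C=C1C(=O)O[C@@H]2CC(CO[Si](c3ccccc3)(c3ccccc3)C(C)(C)C)=C([C@H](C)CCCO[Si](c3ccccc3)(c3ccccc3)C(C)(C)C)[C@@H](O[Si](C)(C)C(C)(C)C)[C@H]12 | intermediate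
22 | (3aS,4S,7aR)-6-{[(tert-butyldiphenylsilyl)oxy]methyl}-5-{(2R)-5-[(tert-butyldiphenylsilyl)oxy]pentan-2-yl}-4-hydroxy-3-methylidene-3a,4,7,7a-tetrahydro-1-benzofuran-2(3H)-one | C=C1C(=O)O[C@@H]2CC(CO[Si](c3ccccc3)(c3ccccc3)C(C)(C)C)=C([C@H](C)CCCO[Si](c3ccccc3)(c3ccccc3)C(C)(C)C)[C@@H](O)[C@H]12 | intermediate
23 | angelic acid, (2Z)-2-methylbut-2-enoic acid | C/C=C(/C)C(=O)O | starting material
24 | (2Z)-2-methylbut-2-enoic 2,4,6-trichlorobenzoic anhydride | C/C=C(/C)C(=O)OC(=O)c1c(Cl)cc(Cl)cc1Cl | intermediate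
25 | (3aR,4S,7aR)-6-{[(tert-butyldiphenylsilyl)oxy]methyl}-5-{(2R)-5-[(tert-butyldiphenylsilyl)oxy]pentan-2-yl}-3-methylidene-2-oxo-2,3,3a,4,7,7a-hexahydro-1-benzofuran-4-yl (2Z)-2-methylbut-2-enoate | C=C1C(=O)O[C@@H]2CC(CO[Si](c3ccccc3)(c3ccccc3)C(C)(C)C)=C([C@H](C)CCCO[Si](c3ccccc3)(c3ccccc3)C(C)(C)C)[C@@H](OC(=O)/C(C)=C\C)[C@H]12 | intermediate
26 | (3aR,4S,7aR)-6-(hydroxymethyl)-5-[(2R)-5-hydroxypentan-2-yl]-3-methylidene-2-oxo-2,3,3a,4,7,7a-hexahydro-1-benzofuran-4-yl (2Z)-2-methylbut-2-enoate | C=C1C(=O)O[C@@H]2CC(CO)=C([C@H](C)CCCO)[C@@H](OC(=O)/C(C)=C\C)[C@H]12 | target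

**Step count and risks**

Total steps: 14. Longest linear sequence: 14 (from 1).

Steps most likely to fail:

1. Step 2. Capture of the C8 oxocarbenium ion by the C7 enol may lose to O-cyclisation of the keto sulfone enol or to dehydration of an aldol intermediate, and the relay from C10 to C8 would then be lost.

2. Step 3. Bond formation at the tertiary sulfonyl carbon may stall or reverse (retro-Michael), and the new aldehyde may aldolise onto C7. The fallback sets out from 6 and comes back at 13.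
   - Iridium-catalysed allylic alkylation with methyl (E)-but-2-en-1-yl carbonate ([Ir(cod)Cl]2, a BINOL-derived bis(1-phenylethyl)amine phosphoramidite ligand, LiOt-Bu, THF) should give the branched C5-(but-3-en-2-yl) ketone F1, with C4 set by the ligand.
   - NaBH4/CeCl3·7H2O as in step 5 gives the C6 alcohol F2.
   - TBSOTf/2,6-lutidine gives the silyl ether F3.
   - Linear-selective hydroformylation (Rh(acac)(CO)2, 4,5-bis(diphenylphosphino)-9,9-dimethylxanthene, CO/H2, toluene) gives the aldehyde F4.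
   - NaBH4 in MeOH reduces F4 to 13.

3. Step 5. Hydride delivery may show poor facial selectivity, because both faces of the C6 ketone are hindered. The fallback sets out from 9 and comes back at 10 by reagent control instead of substrate control: (R)-1-methyl-3,3-diphenyltetrahydro-1H,3H-pyrrolo[1,2-c][1,3,2]oxazaborole with catecholborane in toluene at −78 °C, which spares the alkene. The quaternary C5 acts as the large group. No new compound arises (F0).

**Further compounds**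

F1 | step 3 | methyl 2-[(1R,4R,5R)-2-[(2R)-but-3-en-2-yl]-7-methoxy-3-oxo-2-(phenylsulfonyl)-6-oxabicyclo[3.2.1]octan-4-yl]acetate (side chain opposite the bridge) | COC(=O)C[C@H]1C(=O)[C@](S(=O)(=O)c3ccccc3)([C@H](C)C=C)[C@@H]2C[C@H]1OC2OC
F2 | step 3 | C3 alcohol of F1 (hydroxyl equatorial, trans to the acetate arm) | COC(=O)C[C@H]1[C@H](O)[C@](S(=O)(=O)c3ccccc3)([C@H](C)C=C)[C@@H]2C[C@H]1OC2OC
F3 | step 3 | tert-butyldimethylsilyl ether of F2 | COC(=O)C[C@H]1[C@H](O[Si](C)(C)C(C)(C)C)[C@](S(=O)(=O)c3ccccc3)([C@H](C)C=C)[C@@H]2C[C@H]1OC2OC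
F4 | step 3 | methyl 2-[3-[(tert-butyldimethylsilyl)oxy]-7-methoxy-2-[(2R)-5-oxopentan-2-yl]-2-(phenylsulfonyl)-6-oxabicyclo[3.2.1]octan-4-yl]acetate (ring configured as in 13) | COC(=O)C[C@H]1[C@H](O[Si](C)(C)C(C)(C)C)[C@](S(=O)(=O)c3ccccc3)([C@H](C)CCC=O)[C@@H]2C[C@H]1OC2OC
F0 | step 5 | none | none
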